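**Plan**

1. Numbering used throughout: naphthalene C1 (bears ring C), C2 (bears CH2–ring D), C3 (OH), C4 (H), C4a, C5 (OMe), C6 (OH), C7 (OMe), C8 (H), C8a. Ring A is C1–C2–C3–C4–C4a–C8a and ring B is C4a–C8a.
2. Enabling feature: the ring A edge C1–C2–C3–C4 is a 1,3-oxygenated four-carbon chain (ring C on C1, hydroxyl on C3) whose C4 hangs on ring B at C4a, and C8a lies para to the C6 hydroxyl. Ring A is therefore a γ-aryl β-diketone folded by one C1–C8a bond.
3. Retrosynthetic cuts, in order: the three ArO–S bonds; C1–C8a (ring A); C2–C3 (aldol, then oxidation at C3); C2–CH2(ring D) (enone, then hydrogenation); C4–C4a (aryllithium plus oxirane).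
4. Forward: rings C, D and B are bought as 2,4-dihydroxyacetophenone, 3,4-dihydroxybenzaldehyde and 2,6-dimethoxyphenol. The chain is joined C2–CH2, then C4a–C4, then C2–C3. Ring A is the only ring made and closes in the penultimate step.
5. Stereochemistry: the target has no stereocentre. The C2/C3 centres of intermediates are uncontrolled and are erased by oxidation and aromatisation.

Key step: step 13

Assumption: the C1–aryl axis carries no descriptor in the target and is treated as configurationally undefined; sp3 centres of intermediates are carried as racemic or diastereomeric mixtures (tosyl = 4-methylbenzenesulfonyl).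

**Route**

Step 1
Reactants: 1 2,4-dihydroxyacetophenone
Product: 2 2-hydroxy-4-(tosyloxy)acetophenone
Conditions: TsCl (1.05 equiv), K2CO3, acetone, rt
Reagents that add atoms: p-toluenesulfonyl chloride, Cc1ccc(cc1)S(Cl)(=O)=O
Why: O-sulfonylation goes to the 4-hydroxyl because the 2-hydroxyl is held in a hydrogen bond to the acetyl carbonyl and is far less nucleophilic.

Step 2
Reactants: 2 2-hydroxy-4-(tosyloxy)acetophenone
Product: 3 2-methoxy-4-(tosyloxy)acetophenone
Conditions: MeI, K2CO3, DMF, rt to 40 °C
Reagents that add atoms: iodomethane, CI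
Why: Williamson O-methylation of the remaining chelated phenol runs under carbonate conditions that leave the aryl sulfonate untouched.

Step 3
Reactants: 4 3,4-dihydroxybenzaldehyde
Product: 5 3,4-bis(tosyloxy)benzaldehyde
Conditions: TsCl (2.2 equiv), K2CO3, acetone, reflux
Reagents that add atoms: p-toluenesulfonyl chloride, Cc1ccc(cc1)S(Cl)(=O)=O
Why: Exhaustive O-sulfonylation of the catechol turns ring D into an electron-poor arene that stays inert in every later acid step.

Step 4
Reactants: 3 2-methoxy-4-(tosyloxy)acetophenone; 5 3,4-bis(tosyloxy)benzaldehyde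
Product: 6 (E)-1-(2-methoxy-4-tosyloxyphenyl)-3-[3,4-bis(tosyloxy)phenyl]prop-2-en-1-one
Conditions: BF3·OEt2 (0.5 equiv), 1,4-dioxane, rt
Reagents that add atoms: none
Why: An acid-mediated Claisen–Schmidt condensation (enolisation of the methyl ketone by BF3, aldol addition, dehydration) forms the C2–CH2 bond as the E-enone without the hydroxide that would cleave aryl sulfonates.

Step 5
Reactants: 6 chalcone
Product: 7 1-(2-methoxy-4-tosyloxyphenyl)-3-[3,4-bis(tosyloxy)phenyl]propan-1-one
Conditions: H2 (1 atm), Pd/C, EtOAc, rt, stopped after one equivalent of H2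
Reagents that add atoms: none
Why: Heterogeneous catalytic hydrogenation saturates the conjugated C=C faster than the aryl ketone, and aryl tosylates are inert to Pd/C under a balloon of hydrogen.

Step 6
Reactants: 8 2,6-dimethoxyphenol
Product: 9 2-(benzyloxy)-1,3-dimethoxybenzene
Conditions: BnBr, K2CO3, acetone, reflux
Reagents that add atoms: benzyl bromide, BrCc1ccccc1
Why: Williamson benzylation masks the only acidic site of ring B, and the benzyloxy group, wedged between two methoxy groups, is twisted out of conjugation so that it does not direct the next substitution.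

Step 7
Reactants: 9 2-(benzyloxy)-1,3-dimethoxybenzene
Product: 10 2-(benzyloxy)-4-bromo-1,3-dimethoxybenzene
Conditions: NBS, MeCN, 0 °C to rt, dark
Reagents that add atoms: N-bromosuccinimide, O=C1CCC(=O)N1Br
Why: Electrophilic aromatic bromination goes para to one methoxy group and ortho to the other, as in 1,2,3-trialkoxybenzenes, and so marks the carbon that becomes C4a.

Step 8
Reactants: 10 2-(benzyloxy)-4-bromo-1,3-dimethoxybenzene
Product: 12 2-[3-(benzyloxy)-2,4-dimethoxyphenyl]ethanol, via aryllithium 11 (not isolated)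
Conditions: n-BuLi, THF, −78 °C; ethylene oxide (THF solution, excess), −78 °C to rt; aqueous NH4Cl
Reagents that add atoms: ethylene oxide, C1CO1
Why: Bromine–lithium exchange followed by ring opening of the epoxide by the aryllithium forms the C4a–C4 bond and brings in C3 at the alcohol level.

Step 9
Reactants: 12 2-[3-(benzyloxy)-2,4-dimethoxyphenyl]ethanol
Product: 13 [3-(benzyloxy)-2,4-dimethoxyphenyl]acetaldehyde
Conditions: Dess–Martin periodinane, CH2Cl2, 0 °C to rt; used at once
Reagents that add atoms: none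
Why: Dess–Martin oxidation gives the enolisable arylacetaldehyde under neutral, non-aqueous conditions that avoid aldol self-condensation.

Step 10
Reactants: 7 dihydrochalcone; 13 [3-(benzyloxy)-2,4-dimethoxyphenyl]acetaldehyde
Product: 15 4-[3-(benzyloxy)-2,4-dimethoxyphenyl]-2-[3,4-bis(tosyloxy)benzyl]-3-hydroxy-1-(2-methoxy-4-tosyloxyphenyl)butan-1-one (syn/anti mixture), via lithium enolate 14 (not isolated)
Conditions: LiN(SiMe3)2, THF, −78 °C; then 13, −78 °C; AcOH quench at −78 °C
Reagents that add atoms: none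
Why: In this directed aldol addition the ketone can enolise only at C2 and its lithium enolate adds to the aldehyde at −78 °C to form C2–C3, while the two new stereocentres are left uncontrolled because C3 is oxidised next and C2 later becomes aromatic.

Step 11
Reactants: 15 aldol adduct
Product: 16 4-[3-(benzyloxy)-2,4-dimethoxyphenyl]-2-[3,4-bis(tosyloxy)benzyl]-1-(2-methoxy-4-tosyloxyphenyl)butane-1,3-dione
Conditions: 2-iodoxybenzoic acid (IBX), EtOAc, 77 °C
Reagents that add atoms: none
Why: Oxidation of β-hydroxy ketones with IBX stops at the β-diketone without further oxidation at the carbon between the two carbonyls.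

Step 12
Reactants: 16 O-benzyl diketone
Product: 17 2-[3,4-bis(tosyloxy)benzyl]-4-(3-hydroxy-2,4-dimethoxyphenyl)-1-(2-methoxy-4-tosyloxyphenyl)butane-1,3-dione
Conditions: H2 (1 atm), Pd/C, EtOAc/EtOH, rt
Reagents that add atoms: none
Why: Hydrogenolysis of the aryl benzyl ether frees the ring B phenol that must activate C8a, while aryl tosylates and the hindered diketone are left alone.

Step 13
Reactants: 17 free-phenol diketone
Product: 19 3-[3,4-bis(tosyloxy)benzyl]-4-(2-methoxy-4-tosyloxyphenyl)-6,8-dimethoxynaphthalene-2,7-diol (the tri-O-tosyl target), via carbinol 18 (not isolated)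
Conditions: MeSO3H, CH2Cl2, 0 °C to rt
Reagents that add atoms: none
Why: In MeSO3H the 1,3-diketone is protonated at the C1 aryl ketone, ring B attacks that carbon through C8a to give carbinol 18, and ionisation of the doubly benzylic C1–OH, loss of the C2 proton and enolisation of the C3 ketone through C4 aromatise ring A with loss of one water. The closest known reaction type is the acid-catalysed cyclodehydration of γ-aryl β-diketones and γ-aryl β-keto esters to 2-naphthols, a Friedel–Crafts hydroxyalkylation of the Bradsher cyclodehydration family. Ring A (C1–C2–C3–C4–C4a–C8a) closes in a 6-exo-trig mode with respect to the C1=O bond, which stays outside the new ring, while the attacking C4a=C8a bond of ring B lies inside it. No stereocentre is created in the product, since the C1 and C2 centres of 18 disappear on aromatisation and the C1–aryl axis is not defined in the target. The step needs chemoselectivity for ring B over ring D, whose attack on C1 or C3 would close a five-membered indene, and this is secured by the free C6 hydroxyl para to C8a on ring B set against two electron-withdrawing sulfonates on ring D, with ring C switched off by its carbonyl and its sulfonate. Regioselectivity is built in, because C8a is the only unsubstituted carbon ortho to the C4 methylene and only the C1 carbonyl can be reached from it through a six-membered ring, the C3 carbonyl being only four atoms away.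

Step 14
Reactants: 19 tri-O-tosyl naphthol
Product: 20 3-(3,4-dihydroxybenzyl)-4-(4-hydroxy-2-methoxyphenyl)-6,8-dimethoxynaphthalene-2,7-diol (target)
Conditions: KOH, MeOH/H2O (degassed), 65 °C, under argon; then aqueous HCl
Reagents that add atoms: none
Why: Sulfonate ester hydrolysis by attack at sulfur releases the three phenols with their aryl–O bonds intact, and exclusion of oxygen protects the catecholate and naphtholate until acidification.

**Compound list**

1 | 2,4-dihydroxyacetophenone | CC(=O)c1ccc(O)cc1O | starting material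
2 | 2-hydroxy-4-(tosyloxy)acetophenone | CC(=O)c1ccc(OS(=O)(=O)c2ccc(C)cc2)cc1O | intermediate
3 | 2-methoxy-4-(tosyloxy)acetophenone | CC(=O)c1ccc(OS(=O)(=O)c2ccc(C)cc2)cc1OC | intermediate
4 | 3,4-dihydroxybenzaldehyde | O=Cc1ccc(O)c(O)c1 | starting material
5 | 3,4-bis(tosyloxy)benzaldehyde | O=Cc1ccc(OS(=O)(=O)c2ccc(C)cc2)c(OS(=O)(=O)c2ccc(C)cc2)c1 | intermediate
6 | (E)-1-(2-methoxy-4-tosyloxyphenyl)-3-[3,4-bis(tosyloxy)phenyl]prop-2-en-1-one | COc1cc(OS(=O)(=O)c2ccc(C)cc2)ccc1C(=O)/C=C/c1ccc(OS(=O)(=O)c2ccc(C)cc2)c(OS(=O)(=O)c2ccc(C)cc2)c1 | intermediate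
7 | 1-(2-methoxy-4-tosyloxyphenyl)-3-[3,4-bis(tosyloxy)phenyl]propan-1-one | COc1cc(OS(=O)(=O)c2ccc(C)cc2)ccc1C(=O)CCc1ccc(OS(=O)(=O)c2ccc(C)cc2)c(OS(=O)(=O)c2ccc(C)cc2)c1 | intermediate
8 | 2,6-dimethoxyphenol | COc1cccc(OC)c1O | starting material
9 | 2-(benzyloxy)-1,3-dimethoxybenzene | COc1cccc(OC)c1OCc1ccccc1 | intermediate
10 | 2-(benzyloxy)-4-bromo-1,3-dimethoxybenzene | COc1ccc(Br)c(OC)c1OCc1ccccc1 | intermediate
11 | [3-(benzyloxy)-2,4-dimethoxyphenyl]lithium (not isolated) | [Li]c1ccc(OC)c(OCc2ccccc2)c1OC | intermediate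
12 | 2-[3-(benzyloxy)-2,4-dimethoxyphenyl]ethanol | OCCc1ccc(OC)c(OCc2ccccc2)c1OC | intermediate
13 | [3-(benzyloxy)-2,4-dimethoxyphenyl]acetaldehyde | O=CCc1ccc(OC)c(OCc2ccccc2)c1OC | intermediate
14 | lithium (Z)-enolate of 7 (not isolated) | [Li]O/C(=C\Cc1ccc(OS(=O)(=O)c2ccc(C)cc2)c(OS(=O)(=O)c2ccc(C)cc2)c1)c1ccc(OS(=O)(=O)c2ccc(C)cc2)cc1OC | intermediate
15 | 4-[3-(benzyloxy)-2,4-dimethoxyphenyl]-2-[3,4-bis(tosyloxy)benzyl]-3-hydroxy-1-(2-methoxy-4-tosyloxyphenyl)butan-1-one (syn/anti mixture, racemic) | COc1cc(OS(=O)(=O)c2ccc(C)cc2)ccc1C(=O)C(Cc1ccc(OS(=O)(=O)c2ccc(C)cc2)c(OS(=O)(=O)c2ccc(C)cc2)c1)C(O)Cc1ccc(OC)c(OCc2ccccc2)c1OC | intermediate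
16 | 4-[3-(benzyloxy)-2,4-dimethoxyphenyl]-2-[3,4-bis(tosyloxy)benzyl]-1-(2-methoxy-4-tosyloxyphenyl)butane-1,3-dione (racemic) | COc1cc(OS(=O)(=O)c2ccc(C)cc2)ccc1C(=O)C(Cc1ccc(OS(=O)(=O)c2ccc(C)cc2)c(OS(=O)(=O)c2ccc(C)cc2)c1)C(=O)Cc1ccc(OC)c(OCc2ccccc2)c1OC | intermediate
17 | 2-[3,4-bis(tosyloxy)benzyl]-4-(3-hydroxy-2,4-dimethoxyphenyl)-1-(2-methoxy-4-tosyloxyphenyl)butane-1,3-dione (racemic) | COc1cc(OS(=O)(=O)c2ccc(C)cc2)ccc1C(=O)C(Cc1ccc(OS(=O)(=O)c2ccc(C)cc2)c(OS(=O)(=O)c2ccc(C)cc2)c1)C(=O)Cc1ccc(OC)c(O)c1OC | intermediate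
18 | 3-[3,4-bis(tosyloxy)benzyl]-4,7-dihydroxy-4-(2-methoxy-4-tosyloxyphenyl)-6,8-dimethoxy-3,4-dihydronaphthalen-2(1H)-one (not isolated, stereocentres undefined) | COc1cc(OS(=O)(=O)c2ccc(C)cc2)ccc1C1(O)C(Cc2ccc(OS(=O)(=O)c3ccc(C)cc3)c(OS(=O)(=O)c3ccc(C)cc3)c2)C(=O)Cc2c(OC)c(O)c(OC)cc21 | intermediate
19 | 3-[3,4-bis(tosyloxy)benzyl]-4-(2-methoxy-4-tosyloxyphenyl)-6,8-dimethoxynaphthalene-2,7-diol | COc1cc(OS(=O)(=O)c2ccc(C)cc2)ccc1-c1c(Cc2ccc(OS(=O)(=O)c3ccc(C)cc3)c(OS(=O)(=O)c3ccc(C)cc3)c2)c(O)cc2c(OC)c(O)c(OC)cc12 | intermediate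
20 | 3-(3,4-dihydroxybenzyl)-4-(4-hydroxy-2-methoxyphenyl)-6,8-dimethoxynaphthalene-2,7-diol | COc1cc(O)ccc1-c1c(Cc2ccc(O)c(O)c2)c(O)cc2c(OC)c(O)c(OC)cc12 | target

**Step count and risks**

Total steps: 14. Longest linear sequence: 9 (steps 6–14; the branch through steps 1, 2, 4, 5 and 10–14 is equally long).

Steps most likely to fail:

Step 13. The protonated C1 aryl ketone is hindered and conjugated, so addition of ring B may be slower than acid-induced retro-Claisen fragmentation of the 2-substituted diketone or than closure of ring D onto a carbonyl. The fallback moves C1 to the carbinol oxidation level, so that the same C1–C8a bond forms by Friedel–Crafts alkylation with a benzylic cation instead of by hydroxyalkylation of a ketone. Setting out from 17, NaBH4 in MeOH/THF at 0 °C should reduce both carbonyls to the 1,3-diol F1 (diastereomer mixture). CF3CO2H in CH2Cl2 at 0 °C should ionise only the C1 benzylic alcohol, the cation being stabilised by the ortho-methoxy group of ring C, and ring B should capture it through C8a to give the 3-hydroxytetralin F2. Swern oxidation ((COCl)2, DMSO, Et3N, CH2Cl2, −78 °C), chosen because the hindered ring B phenol tolerates it, should give the C3 ketone F3. DDQ in 1,4-dioxane at rt should then dehydrogenate this 2-tetralone-type ketone to the naphthol, which rejoins the route at 19.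

Step 10. Proton transfer from the acidic CH2 of arylacetaldehyde 13 to enolate 14, and self-condensation of 13, may outrun the cross-aldol addition. The fallback forms C2–C3 by C-acylation of the enolate at the acid oxidation level, which needs neither the aldehyde nor the later oxidation. Setting out from 12, TEMPO (catalytic) and PhI(OAc)2 in MeCN/H2O should give the arylacetic acid F4, and (COCl)2 with catalytic DMF in CH2Cl2 should convert it into the acid chloride F5. Enolate 14, prepared from 7 as in step 10 and used in two equivalents so that the second takes up the acidic C2 proton of the product and returns as 7, is acylated with F5 in THF at −78 °C. This should give the diketone directly and rejoins the route at 16.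

Step 8. Opening of ethylene oxide by the chelated aryllithium is slow, so coupling of 11 with the 1-bromobutane formed in the exchange, or metalation at the benzylic OCH2, may compete on warming. The fallback replaces the organolithium by a cross-coupling and an oxidative cleavage. Setting out from 10, Stille coupling with allyltributylstannane (Pd(PPh3)4, toluene, 100 °C) should give the allylarene F6. Lemieux–Johnson cleavage (OsO4 catalytic, NaIO4, 2,6-lutidine, 1,4-dioxane/H2O, rt) should then cut the terminal alkene to the arylacetaldehyde, which replaces steps 8 and 9 and rejoins the route at 13.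

**Further compounds**

F1 | step 13 | 2-[3,4-bis(tosyloxy)benzyl]-4-(3-hydroxy-2,4-dimethoxyphenyl)-1-(2-methoxy-4-tosyloxyphenyl)butane-1,3-diol (diastereomer mixture) | COc1cc(OS(=O)(=O)c2ccc(C)cc2)ccc1C(O)C(Cc1ccc(OS(=O)(=O)c2ccc(C)cc2)c(OS(=O)(=O)c2ccc(C)cc2)c1)C(O)Cc1ccc(OC)c(O)c1OC
F2 | step 13 | 3-[3,4-bis(tosyloxy)benzyl]-4-(2-methoxy-4-tosyloxyphenyl)-6,8-dimethoxy-1,2,3,4-tetrahydronaphthalene-2,7-diol (diastereomer mixture) | COc1cc(OS(=O)(=O)c2ccc(C)cc2)ccc1C1C(Cc2ccc(OS(=O)(=O)c3ccc(C)cc3)c(OS(=O)(=O)c3ccc(C)cc3)c2)C(O)Cc2c(OC)c(O)c(OC)cc21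
F3 | step 13 | 3-[3,4-bis(tosyloxy)benzyl]-7-hydroxy-4-(2-methoxy-4-tosyloxyphenyl)-6,8-dimethoxy-3,4-dihydronaphthalen-2(1H)-one (diastereomer mixture) | COc1cc(OS(=O)(=O)c2ccc(C)cc2)ccc1C1C(Cc2ccc(OS(=O)(=O)c3ccc(C)cc3)c(OS(=O)(=O)c3ccc(C)cc3)c2)C(=O)Cc2c(OC)c(O)c(OC)cc21
F4 | step 10 | [3-(benzyloxy)-2,4-dimethoxyphenyl]acetic acid | OC(=O)Cc1ccc(OC)c(OCc2ccccc2)c1OC
F5 | step 10 | [3-(benzyloxy)-2,4-dimethoxyphenyl]acetyl chloride | ClC(=O)Cc1ccc(OC)c(OCc2ccccc2)c1OC
F6 | step 8 | 1-allyl-3-(benzyloxy)-2,4-dimethoxybenzene | C=CCc1ccc(OC)c(OCc2ccccc2)c1OC
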